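**Retrosynthetic overview**

- Feature: in the cis-fused 3,7-dioxabicyclo[3.3.0]octane the two halves Ar–C2H(O3)–C1(OH)–C8H2–O7 and Ar–C6H(O7)–C5(OH)–C4H2–O3 are identical and share the C1–C5 bridgehead bond. Each half is an (E)-2-substituted cinnamyl alcohol with one oxygen added to each alkene carbon, so the skeleton maps onto an achiral (E,E)-2,3-bis(arylidene)butane-1,4-diol.
- Disconnection 1 (last rings): the O3–C2 and O7–C6 bonds of the two tetrahydrofurans, from a C2-symmetric bis(aryl oxirane) diol by invertive 5-endo opening at each benzylic carbon by the CH2OH of the other half. The oxirane oxygens remain as the C1 and C5 hydroxyls.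
- Disconnection 2 (key): the four oxirane C–O bonds, by two-fold titanium–tartrate epoxidation of the diene diol. D-(−)-diethyl tartrate should set all four centres R, which after inversion at C2 and C6 is (1R,2S,5R,6S).
- Disconnection 3: the diene diol from vanillin and dimethyl succinate by two-fold Stobbe condensation, esterification, phenol mesylation and i-Bu2AlH reduction.
- Ring order: both oxiranes (step 6), then tetrahydrofuran ring 1 and ring 2 (step 7); the phenols are freed last.

Key step: step 6

Remark: on every alkene of 5–8, E means aryl anti to the carboxyl or CH2OH carbon and syn to the central C–C bond. Syn oxygen transfer to this geometry followed by inversion at the benzylic carbon places each aryl group exo, cis to the neighbouring bridgehead hydroxyl, as the target requires.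

**Route**

Step 1
Reactants: 1 vanillin
Product: 2 3-methoxy-4-(methoxymethoxy)benzaldehyde
Conditions: MOMCl, iPr2NEt, CH2Cl2, 0 °C to rt
Reagents that add atoms: chloromethyl methyl ether (MOMCl), COCCl
Why: O-alkylation of the phenol (Williamson-type MOM ether formation) masks the acidic hydroxyl so that the aldehyde stays electrophilic under the alkoxide conditions of step 2.

Step 2
Reactants: 2 3-methoxy-4-(methoxymethoxy)benzaldehyde (2 equiv); 3 dimethyl succinate
Product: 5 (2E,3E)-2,3-bis[3-methoxy-4-(methoxymethoxy)benzylidene]succinic acid, via mono-arylidene half-ester 4 (not isolated)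
Conditions: KOtBu (3 equiv), t-BuOH, reflux; then cold 1 M HCl to pH 3; crystallisation
Reagents that add atoms: none
Why: Two-fold Stobbe condensation, in which at each succinate α-carbon the enolate adds to the aldehyde, the alkoxide lactonises onto the distal ester and E1cB opening gives the arylidene carboxylate, so both esters are consumed and the diacid should form with aryl anti to carboxyl (E) on both alkenes, minor geometric isomers being removed by crystallisation.

Step 3
Reactants: 5 (2E,3E)-2,3-bis[3-methoxy-4-(methoxymethoxy)benzylidene]succinic acid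
Product: 6 dimethyl (2E,3E)-2,3-bis(4-hydroxy-3-methoxybenzylidene)succinate
Conditions: H2SO4 (cat.), MeOH, reflux
Reagents that add atoms: methanol, CO
Why: Fischer esterification of both conjugated acids with concurrent acid-catalysed methanolysis of the two aryl MOM acetals, the alkene geometry being untouched.

Step 4
Reactants: 6 dimethyl (2E,3E)-2,3-bis(4-hydroxy-3-methoxybenzylidene)succinate
Product: 7 dimethyl (2E,3E)-2,3-bis[3-methoxy-4-(methylsulfonyloxy)benzylidene]succinate
Conditions: MsCl, Et3N, CH2Cl2, 0 °C
Reagents that add atoms: methanesulfonyl chloride, CS(=O)(=O)Cl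
Why: O-sulfonylation of the phenols, which are the only nucleophilic sites, installs the electron-withdrawing groups that later keep the benzylic oxiranes from ionising.

Step 5
Reactants: 7 dimethyl (2E,3E)-2,3-bis[3-methoxy-4-(methylsulfonyloxy)benzylidene]succinate
Product: 8 (2E,3E)-2,3-bis[3-methoxy-4-(methylsulfonyloxy)benzylidene]butane-1,4-diol
Conditions: i-Bu2AlH (5 equiv), CH2Cl2, −78 to −40 °C; then aq. KNaC4H4O6
Reagents that add atoms: none
Why: 1,2-Reduction of the two conjugated esters by the aluminium hydride should give the allylic alcohols without touching the alkenes, aryl sulfonates being inert to this reagent at low temperature.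

Step 6
Reactants: 8 (2E,3E)-2,3-bis[3-methoxy-4-(methylsulfonyloxy)benzylidene]butane-1,4-diol
Product: 10 [(2R,2'R,3R,3'R)-3,3'-bis[3-methoxy-4-(methylsulfonyloxy)phenyl]-[2,2'-bioxirane]-2,2'-diyl]dimethanol, via mono-oxirane 9 (not isolated)
Conditions: Ti(OiPr)4 (0.4 equiv), D-(−)-diethyl tartrate (0.5 equiv), t-BuOOH (4 equiv, anhydrous in decane), 4 Å molecular sieves, CH2Cl2, −20 °C; then saturated aq. Na2SO4, Et2O, filtration
Reagents that add atoms: tert-butyl hydroperoxide, CC(C)(C)OO
Why: Sharpless asymmetric epoxidation: each primary allylic alkoxide and t-BuOOH bind to the titanium tartrate, and the coordinated peroxide oxygen is passed to one enantioface of the adjacent trisubstituted alkene; the closest known cases are (E)-2-substituted cinnamyl alcohols such as (E)-2-methyl- and (E)-2-phenylcinnamyl alcohol. Each oxirane closes by concerted syn oxygen-atom transfer across the C=C bond, both C–O bonds of a ring forming in one event, so the E geometry fixes aryl trans to CH2OH within each ring. The absolute configuration of all four new stereocentres (2R,3R in each oxirane) is set by the D-(−)-tartrate ligand acting through the allylic hydroxyl, the mirror image of the (2S,3S) outcome known for L-(+)-tartrate with (E)-cinnamyl alcohols. The step needs the same enantioface choice at both alkenes; the two aryl groups cis to the central bond twist the diene out of conjugation, so the two allylic alcohols should react independently, and a wrong choice at one end gives the meso-type (R,R,S,S) diastereomer, removable by chromatography, which should raise the enantiomeric purity of the C2-symmetric product. The mesylates on the para oxygens withdraw electron density and should keep the benzylic oxiranes intact under the Lewis-acidic conditions.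

Step 7
Reactants: 10 [(2R,2'R,3R,3'R)-3,3'-bis[3-methoxy-4-(methylsulfonyloxy)phenyl]-[2,2'-bioxirane]-2,2'-diyl]dimethanol
Product: 12 (1R,2S,5R,6S)-2,6-bis[3-methoxy-4-(methylsulfonyloxy)phenyl]-3,7-dioxabicyclo[3.3.0]octane-1,5-diol, via spiro-oxirane tetrahydrofuran 11 (not isolated)
Conditions: (+)-10-camphorsulfonic acid (10 mol %), CH2Cl2, 0 °C to rt
Reagents that add atoms: none
Why: Acid-catalysed intramolecular oxirane opening (5-endo-tet, the 4-exo alternative being blocked at the fully substituted carbon), in which the CH2OH of the other half attacks each protonated oxirane at its benzylic carbon from the back, inverting it from R to S and leaving the oxirane oxygen as the bridgehead hydroxyl, so the second closure should give the cis-fused bicycle with both aryl groups exo.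

Step 8
Reactants: 12 (1R,2S,5R,6S)-2,6-bis[3-methoxy-4-(methylsulfonyloxy)phenyl]-3,7-dioxabicyclo[3.3.0]octane-1,5-diol
Product: 13 (1R,2S,5R,6S)-2,6-bis(4-hydroxy-3-methoxyphenyl)-3,7-dioxabicyclo[3.3.0]octane-1,5-diol
Conditions: KOH, MeOH/H2O, 50 °C; then 1 M HCl to pH 6
Reagents that add atoms: none
Why: Alkaline hydrolysis of the aryl sulfonates, in which hydroxide attacks sulfur and expels the phenoxide, should free both phenols while the tertiary alcohols and cyclic benzylic ethers are left alone at this moderate temperature.

**Compound list**

1 | vanillin (4-hydroxy-3-methoxybenzaldehyde) | COc1cc(C=O)ccc1O | starting material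
2 | 3-methoxy-4-(methoxymethoxy)benzaldehyde | COCOc1ccc(C=O)cc1OC | intermediate
3 | dimethyl succinate | COC(=O)CCC(=O)OC | starting material
4 | (E)-3-(methoxycarbonyl)-4-[3-methoxy-4-(methoxymethoxy)phenyl]but-3-enoic acid (mono-arylidene half-ester, present as its potassium salt) | COC(=O)/C(=C/c1ccc(OCOC)c(OC)c1)CC(=O)O | intermediate (not isolated)
5 | (2E,3E)-2,3-bis[3-methoxy-4-(methoxymethoxy)benzylidene]succinic acid | OC(=O)/C(=C/c1ccc(OCOC)c(OC)c1)C(=C/c1ccc(OCOC)c(OC)c1)\C(=O)O | intermediate
6 | dimethyl (2E,3E)-2,3-bis(4-hydroxy-3-methoxybenzylidene)succinate | COC(=O)/C(=C/c1ccc(O)c(OC)c1)C(=C/c1ccc(O)c(OC)c1)\C(=O)OC | intermediate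
7 | dimethyl (2E,3E)-2,3-bis[3-methoxy-4-(methylsulfonyloxy)benzylidene]succinate | COC(=O)/C(=C/c1ccc(OS(C)(=O)=O)c(OC)c1)C(=C/c1ccc(OS(C)(=O)=O)c(OC)c1)\C(=O)OC | intermediate
8 | (2E,3E)-2,3-bis[3-methoxy-4-(methylsulfonyloxy)benzylidene]butane-1,4-diol (key-step precursor) | OC/C(=C/c1ccc(OS(C)(=O)=O)c(OC)c1)C(=C/c1ccc(OS(C)(=O)=O)c(OC)c1)\CO | intermediate
9 | mono-oxirane: [(2R,3R)-3-aryl-2-(3-hydroxy-1-arylprop-1-en-2-yl)oxiran-2-yl]methanol, aryl = 3-methoxy-4-(methylsulfonyloxy)phenyl; remaining alkene as in 8 (aryl anti to CH2OH, Z by CIP) | OC/C(=C/c1ccc(OS(C)(=O)=O)c(OC)c1)[C@]1(CO)O[C@@H]1c1ccc(OS(C)(=O)=O)c(OC)c1 | intermediate (not isolated)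
10 | [(2R,2'R,3R,3'R)-3,3'-bis[3-methoxy-4-(methylsulfonyloxy)phenyl]-[2,2'-bioxirane]-2,2'-diyl]dimethanol (key-step product) | OC[C@]1(O[C@@H]1c3ccc(OS(C)(=O)=O)c(OC)c3)[C@]2(CO)O[C@@H]2c4ccc(OS(C)(=O)=O)c(OC)c4 | intermediate
11 | (2R,3R,6S,7R)-7-(hydroxymethyl)-2,6-bis[3-methoxy-4-(methylsulfonyloxy)phenyl]-1,5-dioxaspiro[2.4]heptan-7-ol (one tetrahydrofuran closed, one oxirane left) | COc1cc([C@@H]2OC[C@]3(O[C@@H]3c4ccc(OS(C)(=O)=O)c(OC)c4)[C@@]2(O)CO)ccc1OS(C)(=O)=O | intermediate (not isolated)
12 | (1R,2S,5R,6S)-2,6-bis[3-methoxy-4-(methylsulfonyloxy)phenyl]-3,7-dioxabicyclo[3.3.0]octane-1,5-diol | COc1cc([C@@H]2OC[C@@]3(O)[C@H](c4ccc(OS(C)(=O)=O)c(OC)c4)OC[C@@]23O)ccc1OS(C)(=O)=O | intermediate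
13 | (1R,2S,5R,6S)-2,6-bis(4-hydroxy-3-methoxyphenyl)-3,7-dioxabicyclo[3.3.0]octane-1,5-diol, equally (1S,3aR,4S,6aR)-1,4-bis(4-hydroxy-3-methoxyphenyl)tetrahydro-1H,3H-furo[3,4-c]furan-3a,6a-diol | COc1cc([C@@H]2OC[C@@]3(O)[C@H](c4ccc(O)c(OC)c4)OC[C@@]23O)ccc1O | target

**Step count and risks**

Total steps: 8. Longest linear sequence: 8 steps (1 to 13).

Steps most likely to fail:

Step 6. The 1,4-diol may tie up the titanium through both hydroxyls, so that turnover and enantioface discrimination fall. Oxygen transfer to the second, more hindered alkene may lag, or the titanium may open the first-formed aryl oxirane before the second transfer. The fallback gives up hydroxyl direction altogether and uses a dioxirane. It sets out from 8 and treats it with the D-fructose-derived Shi ketone (1,2:4,5-di-O-isopropylidene-β-D-erythro-2,3-hexodiulo-2,6-pyranose), KHSO5 (as the triple salt 2KHSO5·KHSO4·K2SO4), K2CO3, Na2B4O7 buffer at pH 10.5 and Bu4NHSO4 in MeCN/dimethoxymethane/H2O at 0 °C. The chiral dioxirane transfers oxygen through a spiro transition state without any metal or Lewis acid, and trisubstituted (E)-styrenyl alkenes are its best substrate class. The D-fructose ketone should attack the same enantioface as D-(−)-tartrate, as it gives (2R,3R)-oxiranes from (E)-cinnamyl-type alcohols. The sequence passes through 9 and comes back to the route at 10. It makes no compound outside the compound list (none F0).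

Step 7. The protonated oxirane may ionise to a benzylic cation instead of being attacked from the back. That would erode the inversion at C2 and C6 or divert material into a semipinacol (Meinwald-type) shift, and the 5-endo attack itself may be slow on the deactivated aryl oxirane. The fallback switches from activating the electrophile to activating the nucleophile. It sets out from 10 and uses NaH (2.2 equiv) in THF at 0 °C to rt, so that the sodium alkoxide of each CH2OH displaces the benzylic oxirane oxygen of the other half in a pure SN2 event with inversion. No cation can form, and the competing 4-exo attack is excluded at the fully substituted carbon. The sequence passes through 11 and comes back to the route at 12. It makes no compound outside the compound list (none F0).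

Step 2. The condensation may stall at the mono-arylidene half-ester, whose CH2 next to a carboxylate is only weakly acidic, and on forcing the aldehyde may be lost to Cannizzaro-type disproportionation or the alkene geometry may scramble. The fallback runs the two condensations separately with re-esterification in between. It sets out from 2 and 3. One equivalent of 2 with 3 (KOtBu, t-BuOH, reflux) should stop at the half-ester 4, now isolated. MeI, K2CO3, DMF should then give dimethyl (E)-2-[3-methoxy-4-(methoxymethoxy)benzylidene]succinate F1. A second Stobbe condensation of F1 with 2 (NaOMe, MeOH, reflux), now at a CH2 flanked by an ester, should give (2E,3E)-2,3-bis[3-methoxy-4-(methoxymethoxy)benzylidene]succinic acid monomethyl ester F2. F2 under the conditions of step 3 is esterified and unmasked, and the fallback comes back to the route at 6.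

**Further compounds**

F0 | step 6 | none | none
F0 | step 7 | none | none
F1 | step 2 | dimethyl (E)-2-[3-methoxy-4-(methoxymethoxy)benzylidene]succinate | COC(=O)/C(=C/c1ccc(OCOC)c(OC)c1)CC(=O)OC
F2 | step 2 | (2E,3E)-2,3-bis[3-methoxy-4-(methoxymethoxy)benzylidene]succinic acid monomethyl ester | COC(=O)/C(=C/c1ccc(OCOC)c(OC)c1)C(=C/c1ccc(OCOC)c(OC)c1)\C(=O)O
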